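I decide to follow one thing in this flask: the rate at which solid electrophile truly reacts, in molar per minute rather than in percent. The solid goes undissolved into free base and protonated nucleophile, and target is the product I can read.

the same everywhere: solid electrophile 0.26 M; protonated nucleophile 0.247 M

| charge | free base | remark | time |
|---|---|---|---|
| winter | 0.20 M | run made earlier |  |
| dawn | 0.28 M | run made earlier |  |
| theta | 0.290 M |  | 30 min |
| gamma | 0.370 M |  | 30 min |

| run | time / min | solid electrophile / % | target / % |
|---|---|---|---|
| winter | 1.33 | 94.6 | 0 |
| winter | 2.00 | 94.6 | 1.3 |
| winter | 3.00 | 91.2 | 0.5 |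
| winter | 4.00 | 90.6 | 0.7 |
| winter | 6.00 | 87.9 | 1.5 |
| winter | 10.0 | 85.9 | 2.1 |
| winter | 15.0 | 83.5 | 2.5 |
| dawn | 0.833 | 96.4 | 0 |
| dawn | 2.50 | 92.9 | 0.5 |
| dawn | 4.00 | 89.2 | 2.0 |
| dawn | 6.00 | 86.5 | 2.3 |
| dawn | 10.0 | 83.8 | 2.4 |
| dawn | 12.0 | 83.7 | 2.6 |
| dawn | 15.0 | 84.1 | 2.6 |

(standard deviation of a reading: 1 percentage point)

1. part of the solid electrophile that has reacted (what has only dissolved counts as not reacted) at the end, theta
2. part of the solid electrophile that has reacted (what has only dissolved counts as not reacted) at the end, gamma
3. what raising the concentration of free base from its lowest to its highest value here does to the part of the solid electrophile that has reacted (what has only dissolved counts as not reacted) (changes below 5 percentage points count as none) (no change / it rises / it falls)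

- at the start none of the solid electrophile is in solution
- what has only dissolved of solid electrophile counts as not reacted

In the winter run 83.5% of the charge is still solid at the last reading, so I take the solution as saturated. On that assumption the concentration of what has dissolved holds steady, and the rate is zero order in the amount of solid. Over the first 6.00 min, target appears at 8.23 × 10⁻⁴ M min⁻¹ on average, read from both runs, and I take that as the early rate. Late on, if the solution stays saturated, the solid that still goes replaces what has reacted. Between 10.0 min and 15.0 min it goes at 5.46 × 10⁻⁴ M min⁻¹, a rough reading, since each point scatters by 1 percentage point. On these two rough readings, one of target and one of solid, the late rate stands at 0.663 of the early one, and I let the next 15.0 min fall by the same factor, to 3.62 × 10⁻⁴ M min⁻¹. I give free base a factor of one, since the two runs differ in target at 6.00 min by 0.8 points, less than the scatter. Averaging these stretches gives my mean drain, the reacted concentration per minute up to the end, of 5.69 × 10⁻⁴ M min⁻¹. That makes my estimate 6.57% reacted in both theta and gamma, with no trend.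

The forecast differs from my number: 2.8% for theta and 3.2% for gamma, with the trend no change, on the ground that most of the loss “is simply dissolution to saturation”.

The flask gives 7.63% for theta and 7.44% for gamma, a change of −0.19 points, so the trend is no change and the forecast's calls stand within their margin.

    nucleophile + acid set free ⇌ protonated nucleophile, settled at all times (K = 12000 M⁻¹)
    2 nucleophile → self-condensation product (k = 1.10 M⁻¹ min⁻¹)
    electrophile + nucleophile → acid set free + target (k = 0.700 M⁻¹ min⁻¹)
    target → over-reaction product (k = 0.100 min⁻¹)
    solid electrophile ⇌ electrophile, rate k5*(cs5 - [electrophile]) while solid is left; crystals form when [electrophile] > cs5 (solubility = 33.0 mM, k = 0.350 min⁻¹)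
    acid set free + free base ⇌ salt of the base, settled at all times (K = 1.30 × 10⁵ M⁻¹)

Theta's mean drain is 6.61 × 10⁻⁴ M min⁻¹, faster than my 5.69 × 10⁻⁴ M min⁻¹, and theta ends with more over-reaction product, 5.93%, than target, 1.70%. A neighbour of theta is charged with 0.065 M of solid electrophile. If the drain ignores the charge, my 5.69 × 10⁻⁴ M min⁻¹ gives 26.3% reacted there. The neighbour gives 30.5%, a mean drain of 6.61 × 10⁻⁴ M min⁻¹, close to theta's, with 20.2% of its charge still solid at the end.

The runs stem from a simulated flask for substances that don't exist; scatter was added.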